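**Plan**

Locants: ring A = C6 (spiro), C7 (Me, OH), C8, C9 (Br), C10, C11 (Me2); ring B = C6, C1=C2, C3 (=C15HBr), C4, C5.
Retrosynthesis: C9–Br ⇒ axial C9 carbinol ⇒ C9 ketone; then C5–C6 and C3–C4 are cut together (retro-[4+2]), opening ring B to the vinylallene C6=C1–C2=C3=C15HBr and a C4=C5 vinyl group held on the C7 oxygen through SiMe2; bromoallene ⇒ propargylic carbinol ⇒ ynone ⇒ butenolide ⇒ ketoisophorone.
Enabling feature: in ring B the cis C1=C2 bond is conjugated with the exocyclic C3=C15 bromoalkene (the retron of a vinylallene Diels–Alder reaction), C4H2–C5H2 is a bare ethylene unit, and the tertiary C7 hydroxyl sits next to the spiro carbon, so it can deliver that ethylene as a tethered vinylsilane.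
Forward: ring A is the ketoisophorone ring throughout; a temporary butenolide (C7–O–C2) locks the Z geometry of C6=C1; the chain is extended to the bromoallene; ring B and the spiro centre form in one cycloaddition; silicon is then excised and C9 adjusted.
Stereochemistry: C9 (asymmetric transfer hydrogenation) → C7 (axial enolate hydroxylation) → C6 (tether, same face as the C7 oxygen); C2 carbinol (catalyst control) → allene axis (anti SN2′) → E-bromoalkene; final C9 by equatorial hydride attack, then inversion by bromide.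

Key step: step 11

Assumption: both Ru–TsDPEN reductions are taken to follow the usual sense of induction, with the unsaturated carbonyl substituent (alkenyl in step 1, alkynyl in step 8) in the place of the aryl group of the standard model.

**Route**

Step 1
Reactants: 1 ketoisophorone (2,6,6-trimethylcyclohex-2-ene-1,4-dione)
Product: 2 (R)-4-hydroxy-2,6,6-trimethylcyclohex-2-en-1-one
Conditions: RuCl[(R,R)-TsDPEN](p-cymene) (cat.), i-PrOH, rt
Reagents that add atoms: none
Why: Noyori asymmetric transfer hydrogenation, a known type of reduction for this dione, should reduce only the unhindered carbonyl (future C9), because the other carbonyl is shielded by the gem-dimethyl and α-methyl groups, and sets the C9 carbinol under catalyst control.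

Step 2
Reactants: 2 (R)-4-hydroxy-2,6,6-trimethylcyclohex-2-en-1-one
Product: 3 (R)-4-[(tert-butyldimethylsilyl)oxy]-2,6,6-trimethylcyclohex-2-en-1-one
Conditions: TBSCl, imidazole, DMF, rt
Reagents that add atoms: tert-butyldimethylsilyl chloride, CC(C)(C)[Si](C)(C)Cl
Why: Standard silylation of a secondary alcohol; the bulky ether keeps the C9 substituent equatorial for step 3 and should survive until step 12.

Step 3
Reactants: 3 (R)-4-[(tert-butyldimethylsilyl)oxy]-2,6,6-trimethylcyclohex-2-en-1-one
Product: 5 (2S,4R)-4-[(tert-butyldimethylsilyl)oxy]-2-hydroxy-2,6,6-trimethylcyclohexan-1-one, via potassium enolate 4 (not isolated)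
Conditions: K[HB(s-Bu)3], THF, −78 °C; then 3-phenyl-2-(phenylsulfonyl)oxaziridine, −78 → −20 °C
Reagents that add atoms: 3-phenyl-2-(phenylsulfonyl)oxaziridine, O=S(=O)(c1ccccc1)N1OC1c1ccccc1
Why: Conjugate hydride addition (the carbonyl is too hindered for 1,2-attack) should give the tetrasubstituted enolate regiospecifically, and Davis hydroxylation by axial attack at C7 on the half-chair with equatorial C9–OSi should place the new hydroxyl axial and trans to the C9 silyloxy group.

Step 4
Reactants: 5 (2S,4R)-4-[(tert-butyldimethylsilyl)oxy]-2-hydroxy-2,6,6-trimethylcyclohexan-1-one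
Product: 7 (6R,7aS)-6-[(tert-butyldimethylsilyl)oxy]-4,4,7a-trimethyl-5,6,7,7a-tetrahydro-1-benzofuran-2(4H)-one, via acyl ylide ester 6 (not isolated)
Conditions: Ph3P=C=C=O, toluene, 110 °C
Reagents that add atoms: (triphenylphosphoranylidene)ketene, O=C=C=P(c1ccccc1)(c1ccccc1)c1ccccc1
Why: The tertiary hydroxyl adds to the cumulated ylide and the ester ylide closes onto the neighbouring ketone by intramolecular Wittig olefination (a known one-pot butenolide synthesis from α-hydroxy ketones), and the five-membered ring forces C2 to lie cis to C7 across the new C6=C1 bond.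

Step 5
Reactants: 7 (6R,7aS)-6-[(tert-butyldimethylsilyl)oxy]-4,4,7a-trimethyl-5,6,7,7a-tetrahydro-1-benzofuran-2(4H)-one
Product: 8 (2Z)-2-[(2S,4R)-4-[(tert-butyldimethylsilyl)oxy]-2-hydroxy-2,6,6-trimethylcyclohexylidene]-N-methoxy-N-methylacetamide
Conditions: MeNH(OMe)·HCl, AlMe3, CH2Cl2, 0 °C → rt
Reagents that add atoms: N,O-dimethylhydroxylamine hydrochloride, Cl.CNOC
Why: Weinreb aminolysis of the lactone by the aluminium amide should open the butenolide without touching the alkene, so the Z geometry is inherited from the ring.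

Step 6
Reactants: 8 (2Z)-2-[(2S,4R)-4-[(tert-butyldimethylsilyl)oxy]-2-hydroxy-2,6,6-trimethylcyclohexylidene]-N-methoxy-N-methylacetamide
Product: 9 (2Z)-2-[(2S,4R)-4-[(tert-butyldimethylsilyl)oxy]-2-{[dimethyl(vinyl)silyl]oxy}-2,6,6-trimethylcyclohexylidene]-N-methoxy-N-methylacetamide
Conditions: ClSiMe2CH=CH2, imidazole, DMAP (cat.), DMF, rt
Reagents that add atoms: chloro(dimethyl)vinylsilane, C=C[Si](C)(C)Cl
Why: Silylation of the tertiary alcohol with a small chlorosilane installs the vinylsilane dienophile on the C7 oxygen and at the same time blocks relactonisation.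

Step 7
Reactants: 9 (2Z)-2-[(2S,4R)-4-[(tert-butyldimethylsilyl)oxy]-2-{[dimethyl(vinyl)silyl]oxy}-2,6,6-trimethylcyclohexylidene]-N-methoxy-N-methylacetamide
Product: 10 (1Z)-1-[(2S,4R)-4-[(tert-butyldimethylsilyl)oxy]-2-{[dimethyl(vinyl)silyl]oxy}-2,6,6-trimethylcyclohexylidene]-4-(trimethylsilyl)but-3-yn-2-one
Conditions: LiC≡CSiMe3 (from HC≡CSiMe3, n-BuLi), THF, −78 → 0 °C
Reagents that add atoms: ethynyltrimethylsilane, C#C[Si](C)(C)C
Why: Weinreb ketone synthesis, in which the chelated tetrahedral intermediate should stop the addition at the ynone stage.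

Step 8
Reactants: 10 (1Z)-1-[(2S,4R)-4-[(tert-butyldimethylsilyl)oxy]-2-{[dimethyl(vinyl)silyl]oxy}-2,6,6-trimethylcyclohexylidene]-4-(trimethylsilyl)but-3-yn-2-one
Product: 11 (1Z,2S)-1-[(2S,4R)-4-[(tert-butyldimethylsilyl)oxy]-2-{[dimethyl(vinyl)silyl]oxy}-2,6,6-trimethylcyclohexylidene]-4-(trimethylsilyl)but-3-yn-2-ol
Conditions: RuCl[(S,S)-TsDPEN](p-cymene) (cat.), i-PrOH, rt
Reagents that add atoms: none
Why: Noyori transfer hydrogenation of an alkynyl ketone (a well-precedented substrate class, including alkenyl alkynyl ketones) should set C2 as S under catalyst control with the alkynyl group in the aryl position of the model.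

Step 9
Reactants: 11 (1Z,2S)-1-[(2S,4R)-4-[(tert-butyldimethylsilyl)oxy]-2-{[dimethyl(vinyl)silyl]oxy}-2,6,6-trimethylcyclohexylidene]-4-(trimethylsilyl)but-3-yn-2-ol
Product: 12 (1Z,2S)-1-[(2S,4R)-4-[(tert-butyldimethylsilyl)oxy]-2-{[dimethyl(vinyl)silyl]oxy}-2,6,6-trimethylcyclohexylidene]but-3-yn-2-ol
Conditions: K2CO3, MeOH, 0 °C, short reaction time
Reagents that add atoms: none
Why: Methanolysis of the C(sp)–Si bond should be much faster than cleavage of the hindered tertiary silyl ether or the TBS ether.

Step 10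
Reactants: 12 (1Z,2S)-1-[(2S,4R)-4-[(tert-butyldimethylsilyl)oxy]-2-{[dimethyl(vinyl)silyl]oxy}-2,6,6-trimethylcyclohexylidene]but-3-yn-2-ol
Product: 14 tert-butyl{[(1R,3S,4Z)-4-[(aR)-4-bromobuta-2,3-dien-1-ylidene]-3-{[dimethyl(vinyl)silyl]oxy}-3,5,5-trimethylcyclohexyl]oxy}dimethylsilane, via propargylic mesylate 13 (not isolated)
Conditions: MsCl, Et3N, THF, −78 °C; then LiCuBr2 (LiBr, CuBr), THF, −78 → 0 °C
Reagents that add atoms: lithium dibromocuprate (from LiBr and CuBr), [Li+].Br[Cu-]Br
Why: Anti SN2′ displacement of a propargylic sulfonate by the bromocuprate, the standard route to configurationally defined bromoallenes, should turn the (S)-carbinol centre into the (aR)-allene axis.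

Step 11
Reactants: 14 tert-butyl{[(1R,3S,4Z)-4-[(aR)-4-bromobuta-2,3-dien-1-ylidene]-3-{[dimethyl(vinyl)silyl]oxy}-3,5,5-trimethylcyclohexyl]oxy}dimethylsilane
Product: 15 tricyclic cycloadduct: ring B carries C1=C2 and the (E)-bromomethylidene at C3; C5 (S) is bonded to SiMe2; a 2,2-dimethyl-1-oxa-2-silacyclopentane (O, Si, C5, C6, C7) is cis-fused to ring A across C6–C7; C6 is R by the sequence rule (same spatial arrangement as 6S in 19); C7 S; C9 R with OTBS
Conditions: toluene (0.01 M), BHT, 130 °C, sealed tube
Reagents that add atoms: none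
Why: Proposed new method: a concerted thermal [4+2] cycloaddition in which the vinylallene C6=C1–C2=C3 (C3=C15 stays behind as the exocyclic bromoalkene) is the diene for the unactivated vinylsilane, allene strain and the two-atom O–Si link making up for the missing activation; the closest known reaction types are the intramolecular Diels–Alder reaction of vinylallenes and the Diels–Alder reaction of dienes with a vinylsilane held by a temporary silicon ether link, neither shown with a 1-bromoallene. Ring B closes as the six-membered [4+2] ring (suprafacial on both partners, C5–C6 and C3–C4 formed together), and the oxasilacyclopentane closes in the fused mode, the silicon-bearing carbon bonding to the near diene terminus C6 because the bridged alternative would need an eight-membered ring. The spiro centre C6 is set by the tether, which can deliver C5 only to the face of ring A that carries the C7 oxygen, while C5 is fixed by the ring fusion and is erased in step 12. The C3=C15 geometry follows from axial-to-geometric transfer: the allene substituent on the attacked face ends cis to C4, and in the (Z,aR) substrate that substituent is bromine, hence the E-bromoalkene. The step needs attack on the bromine side of the allene, against the steric preference of untethered vinylallenes, and the short tether with the ring-derived Z geometry of C6=C1 secures it because the other face cannot be reached. The sp allene carbon C3 has no in-plane substituent, which eases the s-cis conformation despite the quaternary C7, and neither C7 nor C11 bears hydrogen, so the [1,5]-hydrogen shift typical of Z-vinylallenes is excluded.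

Step 12
Reactants: 15 tricyclic cycloadduct
Product: 16 (1S,3R,6S,9E)-9-(bromomethylidene)-1,5,5-trimethylspiro[5.5]undec-7-ene-1,3-diol (hydroxyls trans)
Conditions: Bu4NF·3H2O, DMF, 75 °C
Reagents that add atoms: none
Why: Fluoride adds to the strained five-membered siloxane and the pentacoordinate silicon releases C5 with protonation (the known excision of silicon from temporary silicon connections), the same reagent cleaving the Si–O bond and the TBS ether, while the vinyl bromide has no β-hydrogen to lose.

Step 13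
Reactants: 16 (1S,3R,6S,9E)-9-(bromomethylidene)-1,5,5-trimethylspiro[5.5]undec-7-ene-1,3-diol
Product: 17 (1S,6S,9E)-9-(bromomethylidene)-1-hydroxy-1,5,5-trimethylspiro[5.5]undec-7-en-3-one
Conditions: Dess–Martin periodinane, NaHCO3, CH2Cl2, 0 °C → rt
Reagents that add atoms: none
Why: Only the secondary C9 alcohol can be oxidised, and the neutral Dess–Martin oxidation should spare the β-hydroxy ketone from retro-aldol cleavage and dehydration.

Step 14
Reactants: 17 (1S,6S,9E)-9-(bromomethylidene)-1-hydroxy-1,5,5-trimethylspiro[5.5]undec-7-en-3-one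
Product: 18 (1S,3S,6S,9E)-9-(bromomethylidene)-1,5,5-trimethylspiro[5.5]undec-7-ene-1,3-diol (hydroxyls cis)
Conditions: Li[HB(s-Bu)3], THF, −78 °C
Reagents that add atoms: none
Why: The axial face of the C9 carbonyl is blocked by the syn-axial C7 hydroxyl and C11 methyl, so the bulky hydride should attack equatorially and give the axial alcohol cis to the C7 hydroxyl.

Step 15
Reactants: 18 (1S,3S,6S,9E)-9-(bromomethylidene)-1,5,5-trimethylspiro[5.5]undec-7-ene-1,3-diol
Product: 19 (1S,3R,6S,9E)-3-bromo-9-(bromomethylidene)-1,5,5-trimethylspiro[5.5]undec-7-en-1-ol (target)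
Conditions: CBr4, PPh3, CH2Cl2, 0 °C → rt
Reagents that add atoms: carbon tetrabromide, BrC(Br)(Br)Br
Why: Appel reaction: the alkoxyphosphonium of the axial secondary alcohol should be displaced by bromide from the equatorial direction with inversion, giving the equatorial (R)-bromide, while the hindered tertiary alcohol stays untouched.

**Compound list**

1 | ketoisophorone (2,6,6-trimethylcyclohex-2-ene-1,4-dione) | CC1=CC(=O)CC(C)(C)C1=O | starting material
2 | (R)-4-hydroxy-2,6,6-trimethylcyclohex-2-en-1-one | CC1(C)C[C@@H](O)C=C(C)C1=O | intermediate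
3 | (R)-4-[(tert-butyldimethylsilyl)oxy]-2,6,6-trimethylcyclohex-2-en-1-one | CC1(C)C[C@@H](O[Si](C)(C)C(C)(C)C)C=C(C)C1=O | intermediate
4 | potassium 4-[(tert-butyldimethylsilyl)oxy]-2,6,6-trimethylcyclohex-1-en-1-olate (silyloxy carbon configured as in 3) | CC1(C)C[C@@H](O[Si](C)(C)C(C)(C)C)CC(C)=C1[O-].[K+] | intermediate
5 | (2S,4R)-4-[(tert-butyldimethylsilyl)oxy]-2-hydroxy-2,6,6-trimethylcyclohexan-1-one | CC1(C)C[C@@H](O[Si](C)(C)C(C)(C)C)C[C@](C)(O)C1=O | intermediate
6 | (1S,5R)-5-[(tert-butyldimethylsilyl)oxy]-1,3,3-trimethyl-2-oxocyclohexyl 2-(triphenylphosphoranylidene)acetate | CC1(C)C[C@@H](O[Si](C)(C)C(C)(C)C)C[C@](C)(OC(=O)C=P(c2ccccc2)(c2ccccc2)c2ccccc2)C1=O | intermediate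
7 | (6R,7aS)-6-[(tert-butyldimethylsilyl)oxy]-4,4,7a-trimethyl-5,6,7,7a-tetrahydro-1-benzofuran-2(4H)-one | CC1(C)C[C@@H](O[Si](C)(C)C(C)(C)C)C[C@]2(C)OC(=O)C=C12 | intermediate
8 | (2Z)-2-[(2S,4R)-4-[(tert-butyldimethylsilyl)oxy]-2-hydroxy-2,6,6-trimethylcyclohexylidene]-N-methoxy-N-methylacetamide | CC1(C)C[C@@H](O[Si](C)(C)C(C)(C)C)C[C@](C)(O)/C1=C\C(=O)N(C)OC | intermediate
9 | (2Z)-2-[(2S,4R)-4-[(tert-butyldimethylsilyl)oxy]-2-{[dimethyl(vinyl)silyl]oxy}-2,6,6-trimethylcyclohexylidene]-N-methoxy-N-methylacetamide | CC1(C)C[C@@H](O[Si](C)(C)C(C)(C)C)C[C@](C)(O[Si](C)(C)C=C)/C1=C\C(=O)N(C)OC | intermediate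
10 | (1Z)-1-[(2S,4R)-4-[(tert-butyldimethylsilyl)oxy]-2-{[dimethyl(vinyl)silyl]oxy}-2,6,6-trimethylcyclohexylidene]-4-(trimethylsilyl)but-3-yn-2-one | CC1(C)C[C@@H](O[Si](C)(C)C(C)(C)C)C[C@](C)(O[Si](C)(C)C=C)/C1=C\C(=O)C#C[Si](C)(C)C | intermediate
11 | (1Z,2S)-1-[(2S,4R)-4-[(tert-butyldimethylsilyl)oxy]-2-{[dimethyl(vinyl)silyl]oxy}-2,6,6-trimethylcyclohexylidene]-4-(trimethylsilyl)but-3-yn-2-ol | CC1(C)C[C@@H](O[Si](C)(C)C(C)(C)C)C[C@](C)(O[Si](C)(C)C=C)/C1=C\[C@H](O)C#C[Si](C)(C)C | intermediate
12 | (1Z,2S)-1-[(2S,4R)-4-[(tert-butyldimethylsilyl)oxy]-2-{[dimethyl(vinyl)silyl]oxy}-2,6,6-trimethylcyclohexylidene]but-3-yn-2-ol | CC1(C)C[C@@H](O[Si](C)(C)C(C)(C)C)C[C@](C)(O[Si](C)(C)C=C)/C1=C\[C@H](O)C#C | intermediate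
13 | methanesulfonate of 12 ((1Z,2S)-configured propargylic mesylate) | CC1(C)C[C@@H](O[Si](C)(C)C(C)(C)C)C[C@](C)(O[Si](C)(C)C=C)/C1=C\[C@H](OS(C)(=O)=O)C#C | intermediate
14 | tert-butyl{[(1R,3S,4Z)-4-[(aR)-4-bromobuta-2,3-dien-1-ylidene]-3-{[dimethyl(vinyl)silyl]oxy}-3,5,5-trimethylcyclohexyl]oxy}dimethylsilane | CC1(C)C[C@@H](O[Si](C)(C)C(C)(C)C)C[C@](C)(O[Si](C)(C)C=C)/C1=C\C([H])=[C@]=C([H])Br | intermediate
15 | tricyclic cycloadduct: spiro ring B with C1=C2 and (E)-bromomethylidene at C3; C5 (S) bonded to SiMe2; 2,2-dimethyl-1-oxa-2-silacyclopentane cis-fused to ring A; C6 R, C7 S, C9 R (OTBS) | CC1(C)C[C@@H](O[Si](C)(C)C(C)(C)C)C[C@]2(C)O[Si](C)(C)[C@H]3C/C(=C\Br)C=C[C@@]123 | intermediate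
16 | (1S,3R,6S,9E)-9-(bromomethylidene)-1,5,5-trimethylspiro[5.5]undec-7-ene-1,3-diol | CC1(C)C[C@@H](O)C[C@](C)(O)[C@@]12C=C/C(=C/Br)CC2 | intermediate
17 | (1S,6S,9E)-9-(bromomethylidene)-1-hydroxy-1,5,5-trimethylspiro[5.5]undec-7-en-3-one | CC1(C)CC(=O)C[C@](C)(O)[C@@]12C=C/C(=C/Br)CC2 | intermediate
18 | (1S,3S,6S,9E)-9-(bromomethylidene)-1,5,5-trimethylspiro[5.5]undec-7-ene-1,3-diol | CC1(C)C[C@H](O)C[C@](C)(O)[C@@]12C=C/C(=C/Br)CC2 | intermediate
19 | (1S,3R,6S,9E)-3-bromo-9-(bromomethylidene)-1,5,5-trimethylspiro[5.5]undec-7-en-1-ol | CC1(C)C[C@@H](Br)C[C@](C)(O)[C@@]12C=C/C(=C/Br)CC2 | target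

**Totals**

Total step count: 15. Longest linear sequence: 15 steps (from ketoisophorone 1).

**Steps most likely to fail**

Step 11 (proposed new method). The cycloaddition may be too slow at the congested, fully substituted diene terminus, so that thermal isomerisation or decomposition of the bromoallene, or loss of the axis by epimerisation, wins over ring closure. The fallback uses known reaction types, sets out from compound 9 and comes back at compound 15. Reduction of the Weinreb amide with i-Bu2AlH (THF, −78 °C) should give the (Z)-enal F1. Wittig methylenation (Ph3P=CH2, THF) should give the (Z)-1,3-diene F2. The silicon-tethered intramolecular Diels–Alder reaction of this plain diene with the vinylsilane (toluene, 180–200 °C, sealed tube) should give the tricyclic siloxane F3, in which C3 is the only allylic methylene. Allylic oxidation (CrO3, 3,5-dimethylpyrazole, CH2Cl2) should give the spiro enone F4. Wittig bromomethylenation (Ph3P=CHBr from (bromomethyl)triphenylphosphonium bromide and KOt-Bu, THF, −78 °C) and separation of the two geometric isomers should give compound 15. In this detour the bromoalkene geometry is no longer controlled.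

Step 10. The doubly activated (allylic and propargylic) mesylate may ionise before the cuprate delivers bromide, which would scramble the centre-to-axis transfer, give the propargylic bromide by direct substitution, or lead to capture by the neighbouring silyloxy oxygen. The fallback sets out from compound 10 and comes back at compound 14. Transfer hydrogenation with the enantiomeric catalyst RuCl[(R,R)-TsDPEN](p-cymene) should give the (R)-carbinol F5, and K2CO3/MeOH the terminal alkyne F6. Treatment with SOBr2 and propylene oxide in Et2O at −20 °C should form a bromosulfite that collapses by a syn SNi′ shift, a known conversion of propargylic alcohols into haloallenes. Syn delivery from the (R)-centre gives the same (aR)-bromoallene 14 without a free sulfonate.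

Step 15. At the hindered axial carbinol, elimination toward C8 or C10 and interference by the syn-axial tertiary hydroxyl may outrun clean inversion. The fallback sets out from compound 18 and comes back at compound 19. 1,1′-Sulfonyldiimidazole and NaH in THF should tie both hydroxyls into the cyclic sulfate F7. LiBr in DMF should open it at the secondary carbon C9 with inversion to the lithium sulfate monoester F8. Mild acid hydrolysis (cat. H2SO4, wet THF) should free the tertiary alcohol and give 19.

Further compounds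
F1 | step 11 | (2Z)-2-[(2S,4R)-4-[(tert-butyldimethylsilyl)oxy]-2-{[dimethyl(vinyl)silyl]oxy}-2,6,6-trimethylcyclohexylidene]acetaldehyde | CC1(C)C[C@@H](O[Si](C)(C)C(C)(C)C)C[C@](C)(O[Si](C)(C)C=C)/C1=C\C=O
F2 | step 11 | (Z)-1,3-diene from methylenation of F1 (ring A carrying a prop-2-en-1-ylidene group at C6) | CC1(C)C[C@@H](O[Si](C)(C)C(C)(C)C)C[C@](C)(O[Si](C)(C)C=C)/C1=C\C=C
F3 | step 11 | tricyclic siloxane without the bromomethylidene (C3 is CH2; other centres as in 15) | CC1(C)C[C@@H](O[Si](C)(C)C(C)(C)C)C[C@]2(C)O[Si](C)(C)[C@H]3CCC=C[C@@]123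
F4 | step 11 | tricyclic spiro enone (C3 ketone conjugated with C1=C2; other centres as in 15) | CC1(C)C[C@@H](O[Si](C)(C)C(C)(C)C)C[C@]2(C)O[Si](C)(C)[C@H]3CC(=O)C=C[C@@]123
F5 | step 10 | (1Z,2R)-1-[(2S,4R)-4-[(tert-butyldimethylsilyl)oxy]-2-{[dimethyl(vinyl)silyl]oxy}-2,6,6-trimethylcyclohexylidene]-4-(trimethylsilyl)but-3-yn-2-ol | CC1(C)C[C@@H](O[Si](C)(C)C(C)(C)C)C[C@](C)(O[Si](C)(C)C=C)/C1=C\[C@@H](O)C#C[Si](C)(C)C
F6 | step 10 | (1Z,2R)-1-[(2S,4R)-4-[(tert-butyldimethylsilyl)oxy]-2-{[dimethyl(vinyl)silyl]oxy}-2,6,6-trimethylcyclohexylidene]but-3-yn-2-ol | CC1(C)C[C@@H](O[Si](C)(C)C(C)(C)C)C[C@](C)(O[Si](C)(C)C=C)/C1=C\[C@@H](O)C#C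
F7 | step 15 | cyclic sulfate of diol 18 (sulfate bridging the C7 and C9 oxygens) | CC1(C)C[C@H]2C[C@](C)(OS(=O)(=O)O2)[C@@]13C=C/C(=C/Br)CC3
F8 | step 15 | lithium sulfate monoester of 19 (C7–OSO3Li, C9 equatorial bromide) | CC1(C)C[C@@H](Br)C[C@](C)(OS(=O)(=O)[O-])[C@@]12C=C/C(=C/Br)CC2.[Li+]
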